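**Strategy.** Everything rests on cutting the ester between its carbonyl carbon and C1 of the galloyl ring. The carbonyl is carried on O3 of the flavan C ring as an imidazole-1-carboxylate of tetra-O-benzyl-(−)-epicatechin, so the C3–O bond and the (2R,3R) centres are never touched. C1 of the symmetric galloyl ring lies para to the 4-oxygen; it is brominated through a 2,6-dibenzyloxyphenoxide and converted into an arylmagnesium bromide. In one operation this Grignard reagent displaces imidazolide and forges the aryl–carbonyl bond, joining the two fully protected halves. One hydrogenolysis then frees all six phenols.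

Key step: step 6

Assumption: (−)-epicatechin, whose (2R,3R) configuration is that of the target, and 1,3-bis(benzyloxy)benzene are taken as purchasable.

**Step 1**
Reactants: 1 1,3-bis(benzyloxy)benzene
Product: 4 2,6-bis(benzyloxy)phenol, via aryllithium 2 (not isolated), via dimethyl arylboronate 3 (not isolated)
Conditions: n-BuLi, THF, 0 °C → rt; B(OMe)3, −78 °C → rt; AcOH, 30% H2O2, 0 °C → rt
Reagents that add atoms: hydrogen peroxide, OO (the new oxygen of 4); n-butyllithium, [Li]CCCC (lithium of 2); trimethyl borate, COB(OC)OC (boron group of 3)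
Why: Directed ortho-metalation should lithiate the C2–H flanked and coordinated by both benzyloxy groups, and borate trapping followed by peroxide oxidation (1,2-aryl shift from boron to oxygen) should turn that C–Li bond into C–OH.

**Step 2**
Reactants: 4 2,6-bis(benzyloxy)phenol
Product: 5 2,6-bis(benzyloxy)-4-bromophenol
Conditions: NBS (1.0 equiv), NaH (0.1 equiv), CHCl3, −45 °C → rt
Reagents that add atoms: N-bromosuccinimide, O=C1CCC(=O)N1Br
Why: Electrophilic aromatic bromination run through the phenoxide (catalytic base, chain carried by succinimide anion) should place bromine para to the oxygen, because the phenoxide charge is delivered to C4 while both ortho carbons are blocked.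

**Step 3**
Reactants: 5 2,6-bis(benzyloxy)-4-bromophenol
Product: 6 1,3-bis(benzyloxy)-5-bromo-2-methoxybenzene
Conditions: MeI, K2CO3, DMF, rt
Reagents that add atoms: iodomethane, CI
Why: Williamson ether synthesis should methylate the flanked but acidic phenoxide, and the aryl bromide and benzyl ethers are inert to carbonate.

**Step 4**
Reactants: 7 (−)-epicatechin
Product: 8 5,7,3',4'-tetra-O-benzyl-(−)-epicatechin
Conditions: BnBr (4.4 equiv), K2CO3, DMF, 0 °C → rt, Ar
Reagents that add atoms: benzyl bromide, BrCc1ccccc1
Why: In this Williamson etherification carbonate ionises only the four phenols and not the secondary 3-OH, so O5, O7, O3' and O4' should be capped while C2 and C3 keep their (2R,3R) configuration because no bond to either is broken.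

**Step 5**
Reactants: 8 5,7,3',4'-tetra-O-benzyl-(−)-epicatechin
Product: 9 tetra-O-benzyl-(−)-epicatechin-3-yl 1H-imidazole-1-carboxylate
Conditions: CDI (2 equiv), cat. DMAP, CH2Cl2, rt → 40 °C
Reagents that add atoms: 1,1'-carbonyldiimidazole, O=C(n1ccnc1)n1ccnc1
Why: Azolide acyl transfer from CDI to the only free hydroxyl should give the imidazole-1-carboxylate with retention at C3, since only the O–H bond reacts.

**Step 6**
Reactants: 6 1,3-bis(benzyloxy)-5-bromo-2-methoxybenzene; 9 tetra-O-benzyl-(−)-epicatechin-3-yl 1H-imidazole-1-carboxylate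
Product: 11 tetra-O-benzyl-(−)-epicatechin-3-yl 3,5-bis(benzyloxy)-4-methoxybenzoate, via arylmagnesium bromide 10 (not isolated)
Conditions: 6, Mg turnings, cat. I2, THF, 45 °C; then added slowly (about 1.2 equiv) to 9, THF, −40 → 0 °C; sat. aq. NH4Cl
Reagents that add atoms: magnesium, [Mg] (present in 10 only; no reagent atom remains in 11)
Why: Magnesium inserts into the C–Br bond of 6 to give 10, whose carbanionic carbon is the future C1 of the galloyl ring; 10 adds to the carbamate carbonyl of 9 and the tetrahedral magnesium alkoxide collapses by expelling imidazolide, a far better leaving group than the secondary C3 alkoxide, which forms the aryl–C(=O) bond of 11. The closest known reaction type is the ester synthesis from Grignard reagents and alkyl 1-imidazolecarboxylates, a nucleophilic acyl substitution on an azolide. No ring is closed and no stereocentre is created: C2 and C3 are spectators because the C3–O bond is never broken and the substrate has no enolisable position, so the (2R,3R) configuration of 8 is carried through. The selectivity needed is mono-addition, that is reaction at the azolide and not at the product ester; it is secured by the higher electrophilicity of the N-acylimidazole-type carbonyl, by the deactivation of the product ester through its electron-rich trioxygenated aryl ring and the shielding axial flavanyl group, and by slow addition at low temperature. Regiochemistry on the arene is fixed by the position of bromine, and the benzyl ethers and the aryl methyl ether are inert to the Grignard reagent.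

**Step 7**
Reactants: 11 tetra-O-benzyl-(−)-epicatechin-3-yl 3,5-bis(benzyloxy)-4-methoxybenzoate
Product: 12 (−)-epicatechin 3-O-(4-O-methylgallate)
Conditions: H2 (1 atm), 20% Pd(OH)2/C, THF/MeOH (1:1), rt
Reagents that add atoms: none
Why: Heterogeneous hydrogenolysis should cleave all six benzylic C–O bonds of the aryl benzyl ethers, while the aryl methyl ether, the benzoate at the non-benzylic C3, the more slowly reacting cyclic C2–O1 ether and both stereocentres should survive at 1 atm and rt.

**Compound list**
1 | 1,3-bis(benzyloxy)benzene | c1ccc(COc2cccc(OCc3ccccc3)c2)cc1 | starting material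
2 | 2,6-bis(benzyloxy)phenyllithium | [Li]c1c(OCc2ccccc2)cccc1OCc1ccccc1 | intermediate (not isolated)
3 | dimethyl [2,6-bis(benzyloxy)phenyl]boronate | COB(OC)c1c(OCc2ccccc2)cccc1OCc1ccccc1 | intermediate (not isolated)
4 | 2,6-bis(benzyloxy)phenol | Oc1c(OCc2ccccc2)cccc1OCc1ccccc1 | intermediate
5 | 2,6-bis(benzyloxy)-4-bromophenol | Oc1c(OCc2ccccc2)cc(Br)cc1OCc1ccccc1 | intermediate
6 | 1,3-bis(benzyloxy)-5-bromo-2-methoxybenzene | COc1c(OCc2ccccc2)cc(Br)cc1OCc1ccccc1 | intermediate
7 | (−)-epicatechin, (2R,3R)-2-(3,4-dihydroxyphenyl)chromane-3,5,7-triol | O[C@@H]1Cc2c(O)cc(O)cc2O[C@@H]1c1ccc(O)c(O)c1 | starting material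
8 | 5,7,3',4'-tetra-O-benzyl-(−)-epicatechin, (2R,3R)-5,7-bis(benzyloxy)-2-[3,4-bis(benzyloxy)phenyl]chroman-3-ol | O[C@@H]1Cc2c(OCc3ccccc3)cc(OCc3ccccc3)cc2O[C@@H]1c1ccc(OCc2ccccc2)c(OCc2ccccc2)c1 | intermediate
9 | (2R,3R)-5,7-bis(benzyloxy)-2-[3,4-bis(benzyloxy)phenyl]chroman-3-yl 1H-imidazole-1-carboxylate | O=C(O[C@@H]1Cc2c(OCc3ccccc3)cc(OCc3ccccc3)cc2O[C@@H]1c1ccc(OCc2ccccc2)c(OCc2ccccc2)c1)n1ccnc1 | intermediate
10 | [3,5-bis(benzyloxy)-4-methoxyphenyl]magnesium bromide | COc1c(OCc2ccccc2)cc([Mg]Br)cc1OCc1ccccc1 | intermediate (not isolated)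
11 | (2R,3R)-5,7-bis(benzyloxy)-2-[3,4-bis(benzyloxy)phenyl]chroman-3-yl 3,5-bis(benzyloxy)-4-methoxybenzoate | COc1c(OCc2ccccc2)cc(C(=O)O[C@@H]2Cc3c(OCc4ccccc4)cc(OCc4ccccc4)cc3O[C@@H]2c2ccc(OCc3ccccc3)c(OCc3ccccc3)c2)cc1OCc1ccccc1 | intermediate
12 | (−)-epicatechin 3-O-(4-O-methylgallate), (2R,3R)-2-(3,4-dihydroxyphenyl)-5,7-dihydroxychroman-3-yl 3,5-dihydroxy-4-methoxybenzoate | COc1c(O)cc(C(=O)O[C@@H]2Cc3c(O)cc(O)cc3O[C@@H]2c2ccc(O)c(O)c2)cc1O | target

**Step count.** Total: 7 steps. Longest linear sequence: 5 steps (steps 1, 2, 3, 6, 7, from 1); the epicatechin branch has 4 (steps 4, 5, 6, 7).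

**Steps most likely to fail**

Step 6 (key step). What may go wrong: sluggish magnesium insertion with Wurtz-type homocoupling of the aryl bromide, a second addition of the Grignard reagent to the freshly formed ester, or collapse of the tetrahedral intermediate with loss of the C3 alkoxide instead of imidazolide. The fallback is a palladium-catalysed alkoxycarbonylation (Heck carbonylation) that needs no organomagnesium reagent. It sets out from bromide 6 and alcohol 8 (Pd(OAc)2, Xantphos, carbon monoxide [C-]#[O+] at 1 atm, K3PO4, toluene, 100 °C). The aroylpalladium species formed by oxidative addition and CO insertion should be captured by the C3 oxygen, and the fallback comes back to the route at 11. It makes no new compound (F0).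

Step 4. What may go wrong: C-benzylation of the electron-rich A ring at C6/C8, alkylation of O3 by excess reagent, base-induced epimerisation at C2 through opening of the pyran ring of the free 4'-phenoxide, and air oxidation of the polyphenoxide. The fallback releases the phenoxides gradually from esters. It sets out from 7, which is peracetylated (Ac2O, pyridine) to (−)-epicatechin pentaacetate F1. BnCl, NaH and four equivalents of water in DMF at 0 °C should then cleave the four aryl acetates and benzylate each phenoxide as it is released, giving 3-O-acetyl-5,7,3',4'-tetra-O-benzyl-(−)-epicatechin F2. K2CO3 in MeOH/THF removes the remaining acetate, and the sequence comes back to the route at 8.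

Step 2. What may go wrong: bromination at C3/C5 (ortho and para to the benzyloxy groups) instead of C4, dibromination, or oxidation to the quinone. The fallback installs nitrogen instead of bromine as the first para substituent, with an electrophile that attacks only the para position of a phenoxide. It sets out from 4: azo coupling with benzenediazonium tetrafluoroborate (aq. NaOH/THF, 0 °C) should give 2,6-bis(benzyloxy)-4-(phenyldiazenyl)phenol F3. O-Methylation (MeI, K2CO3, DMF) gives 1,3-bis(benzyloxy)-2-methoxy-5-(phenyldiazenyl)benzene F4. Reductive cleavage of the azo bond (Na2S2O4, EtOH/H2O, 70 °C) gives 3,5-bis(benzyloxy)-4-methoxyaniline F5. A Sandmeyer bromination (t-BuONO, CuBr2, MeCN, 0 → 60 °C) through 3,5-bis(benzyloxy)-4-methoxybenzenediazonium bromide F6 comes back to the route at 6.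

**Further compounds**
F0 | step 6 | none | none
F1 | step 4 | (−)-epicatechin pentaacetate | CC(=O)O[C@@H]1Cc2c(OC(C)=O)cc(OC(C)=O)cc2O[C@@H]1c1ccc(OC(C)=O)c(OC(C)=O)c1
F2 | step 4 | 3-O-acetyl-5,7,3',4'-tetra-O-benzyl-(−)-epicatechin | CC(=O)O[C@@H]1Cc2c(OCc3ccccc3)cc(OCc3ccccc3)cc2O[C@@H]1c1ccc(OCc2ccccc2)c(OCc2ccccc2)c1
F3 | step 2 | 2,6-bis(benzyloxy)-4-(phenyldiazenyl)phenol | Oc1c(OCc2ccccc2)cc(/N=N/c2ccccc2)cc1OCc1ccccc1
F4 | step 2 | 1,3-bis(benzyloxy)-2-methoxy-5-(phenyldiazenyl)benzene | COc1c(OCc2ccccc2)cc(/N=N/c2ccccc2)cc1OCc1ccccc1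
F5 | step 2 | 3,5-bis(benzyloxy)-4-methoxyaniline | COc1c(OCc2ccccc2)cc(N)cc1OCc1ccccc1
F6 | step 2 | 3,5-bis(benzyloxy)-4-methoxybenzenediazonium bromide | COc1c(OCc2ccccc2)cc([N+]#N)cc1OCc1ccccc1.[Br-]
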